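**Plan**
- Retrosynthesis: the three phenols are masked as methyl ethers. The 20-membered ring is cut at C3–C4 of the saturated, function-free C1–C14 chain (C1 on position 6 of the dioxygenated ring B, C14 on position 3 of ring A), which leaves two ester-terminated arms.
- Further cuts: C1=C2 (cinnamate olefination), the diaryl ether bond from the bridging oxygen to position 1 of ring B, and the aryl–alkyl bond from position 3 of ring A to C14.
- Forward: ring A receives its C4–C14 ester arm by B-alkyl Suzuki coupling; Ullmann coupling joins rings A and B; olefination and hydrogenation grow the C1–C3 ester arm.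
- The only new ring, the 20-membered carbocycle, then closes by acyloin coupling (C3–C4). Oxidation to the dione, double deoxygenation and demethylation finish the synthesis.
- Stereochemistry: the target has no stereocentre and no stereogenic double bond. The E-cinnamate and the enediol geometry are transient and are erased.

Key step: step 6

Numbering used below: ring A carries its oxygen substituent (OH or OMe) at position 1, chain carbon C14 at position 3 and the bridging oxygen at position 5. Ring B carries the bridging oxygen at position 1, oxygen substituents at positions 2 and 4, and chain carbon C1 at position 6. The macrocycle skeleton is 2-oxa-1(1,3),3(1,2)-dibenzenacycloheptadecaphane.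

Assumption: the C3=C4 geometry of the bis-silyl enediol is drawn Z (cis-enediolate on sodium); either isomer would serve, since step 7 removes the double bond.

**Step 1**
Reactants: 1 3,5-dimethoxybenzaldehyde
Product: 2 2-bromo-3,5-dimethoxybenzaldehyde
Conditions: NBS (1.0 equiv), MeCN, 0 °C → rt
Reagents that add atoms: N-bromosuccinimide, O=C1CCC(=O)N1Br
Why: Electrophilic aromatic bromination should go to C2, which is ortho and para to the two methoxy groups, whereas C4 is flanked by both methoxy groups and para to the formyl group; this is the well-precedented outcome for this aldehyde.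

**Step 2**
Reactants: 3 methyl undec-10-enoate; 4 3-bromo-5-methoxyphenol
Product: 6 methyl 11-(3-hydroxy-5-methoxyphenyl)undecanoate, via alkyl-9-BBN borane 5 (not isolated)
Conditions: 9-BBN, THF, 0 °C → rt; then 4, PdCl2(dppf) (cat.), K3PO4 (aq., 3 equiv), DMF, 60 °C
Reagents that add atoms: none
Why: 9-BBN hydroborates the terminal alkene anti-Markovnikov without touching the ester, and the B-alkyl Suzuki–Miyaura coupling of the borane with the aryl bromide tolerates the free phenol as its phenoxide, so ring A has no halogen left to interfere in step 3.

**Step 3**
Reactants: 2 2-bromo-3,5-dimethoxybenzaldehyde; 6 methyl 11-(3-hydroxy-5-methoxyphenyl)undecanoate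
Product: 7 methyl 11-[3-(2-formyl-4,6-dimethoxyphenoxy)-5-methoxyphenyl]undecanoate
Conditions: CuI (cat.), picolinic acid (cat.), K3PO4, DMSO, 90 °C
Reagents that add atoms: none
Why: Ullmann-type copper-catalysed diaryl ether synthesis, in which the bromide is activated by its ortho formyl group, the ligand system suits ortho-substituted partners, and the weak anhydrous base leaves the methyl ester and the aldehyde alone.

**Step 4**
Reactants: 7 methyl 11-[3-(2-formyl-4,6-dimethoxyphenoxy)-5-methoxyphenyl]undecanoate
Product: 8 methyl (2E)-3-{3,5-dimethoxy-2-[3-methoxy-5-(11-methoxy-11-oxoundecyl)phenoxy]phenyl}prop-2-enoate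
Conditions: (MeO)2P(O)CH2CO2Me, NaH, THF, 0 °C → rt
Reagents that add atoms: trimethyl phosphonoacetate, COC(=O)CP(=O)(OC)OC
Why: Horner–Wadsworth–Emmons olefination of the aryl aldehyde with the preformed stabilised phosphonate anion should give the E-cinnamate, and that anion is too weakly basic to enolise the remote saturated ester.

**Step 5**
Reactants: 8 methyl (2E)-3-{3,5-dimethoxy-2-[3-methoxy-5-(11-methoxy-11-oxoundecyl)phenoxy]phenyl}prop-2-enoate
Product: 9 methyl 11-{3-[2-(3-methoxy-3-oxopropyl)-4,6-dimethoxyphenoxy]-5-methoxyphenyl}undecanoate
Conditions: H2 (1 atm), 10% Pd/C, EtOAc, rt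
Reagents that add atoms: none
Why: Heterogeneous catalytic hydrogenation saturates the conjugated alkene and leaves the esters, the aryl methyl ethers and the diaryl ether untouched.

**Step 6**
Reactants: 9 methyl 11-{3-[2-(3-methoxy-3-oxopropyl)-4,6-dimethoxyphenoxy]-5-methoxyphenyl}undecanoate
Product: 10 macrocyclic (Z)-C3=C4 enediol bis(trimethylsilyl) ether (20-membered ring; OMe at position 1 of ring A and at positions 2 and 4 of ring B; Me3SiO on C3 and on C4)
Conditions: Na (dispersion, 4.5 equiv), Me3SiCl (6 equiv), toluene, reflux, slow addition of 9 under Ar; filtered and concentrated under Ar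
Reagents that add atoms: chlorotrimethylsilane, C[Si](C)(C)Cl
Why: Electron transfer from the molten, finely divided sodium converts each methyl ester into a ketyl radical anion; the two surface-held ketyls couple to form C3–C4, both methoxides leave as MeOSiMe3, and the resulting 1,2-dicarbonyl takes up two more electrons to give the enediolate, which Me3SiCl silylates on both oxygens. This is the acyloin condensation in its Me3SiCl-trapping (Rühlmann) form, the classical entry to large carbocycles and cyclophanes. The single new ring, the 20-membered carbocycle, closes by end-to-end reductive coupling of the C3 and C4 ester carbons of one molecule held on the same metal surface, so ring closure should compete well with chain growth when 9 is fed in slowly. No stereocentre is formed; the enediol double bond is expected as the Z isomer from the chelated cis-enediolate and is removed in step 7. The step needs reduction of the esters in preference to the diaryl ether and the three aryl methyl ethers, which the aprotic hydrocarbon medium (no ammonia or donor solvent to support arene radical anions) and the much easier reduction of esters should secure, while Me3SiCl scavenges methoxide so that Claisen or Dieckmann condensation of the enolisable arms cannot intervene.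

**Step 7**
Reactants: 10 macrocyclic (Z)-C3=C4 enediol bis(trimethylsilyl) ether
Product: 11 macrocyclic C3,C4-dione (trimethyl ether)
Conditions: Br2 (1.0 equiv, dilute solution added dropwise), CH2Cl2, −78 °C; then concentrated
Reagents that add atoms: none
Why: Oxidative desilylation of an acyloin bis-silyl enediol ether by bromine (Rühlmann dione synthesis) with loss of two Me3SiBr; the tetrasubstituted enediol ether is far more nucleophilic than the anisole rings, so one equivalent of bromine titrated in at −78 °C should be consumed there without generating HBr.

**Step 8**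
Reactants: 11 macrocyclic C3,C4-dione (trimethyl ether)
Product: 13 tri-O-methyl ether of the target (saturated C1–C14 chain), via bis-hydrazone 12 (not isolated)
Conditions: N2H4·H2O (excess), diethylene glycol, 130 °C; then KOH, 195–200 °C with removal of water
Reagents that add atoms: none
Why: Wolff–Kishner reduction (Huang-Minlon procedure) of both carbonyl groups through the bis-hydrazone, which is formed before base is added so that the dione never meets hydroxide; the aryl ethers are not reducible here, and any methyl ether lost to hot alkali would be removed in step 9 anyway.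

**Step 9**
Reactants: 13 tri-O-methyl ether of the target
Product: 14 CNP0173380.0 (triol with OH at position 1 of ring A and at positions 2 and 4 of ring B; 20-membered ring A–O–ring B with saturated C1–C14 chain)
Conditions: BBr3 (6 equiv), CH2Cl2, −78 °C → rt; then MeOH, H2O
Reagents that add atoms: none
Why: Lewis-acid cleavage of the three aryl methyl ethers by BBr3 with loss of MeBr; the diaryl ether and the saturated chain are inert, and there is no stereocentre to disturb.

**Compound list**
1 | 3,5-dimethoxybenzaldehyde | COc1cc(OC)cc(C=O)c1 | starting material
2 | 2-bromo-3,5-dimethoxybenzaldehyde | COc1cc(OC)c(Br)c(C=O)c1 | intermediate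
3 | methyl undec-10-enoate | C=CCCCCCCCCC(=O)OC | starting material
4 | 3-bromo-5-methoxyphenol | COc1cc(O)cc(Br)c1 | starting material
5 | methyl 11-(9-borabicyclo[3.3.1]nonan-9-yl)undecanoate (alkyl-9-BBN borane, not isolated) | COC(=O)CCCCCCCCCCB1C2CCCC1CCC2 | intermediate
6 | methyl 11-(3-hydroxy-5-methoxyphenyl)undecanoate | COC(=O)CCCCCCCCCCc1cc(O)cc(OC)c1 | intermediate
7 | methyl 11-[3-(2-formyl-4,6-dimethoxyphenoxy)-5-methoxyphenyl]undecanoate | COC(=O)CCCCCCCCCCc1cc(OC)cc(Oc2c(C=O)cc(OC)cc2OC)c1 | intermediate
8 | methyl (2E)-3-{3,5-dimethoxy-2-[3-methoxy-5-(11-methoxy-11-oxoundecyl)phenoxy]phenyl}prop-2-enoate | COC(=O)/C=C/c1cc(OC)cc(OC)c1Oc1cc(OC)cc(CCCCCCCCCCC(=O)OC)c1 | intermediate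
9 | methyl 11-{3-[2-(3-methoxy-3-oxopropyl)-4,6-dimethoxyphenoxy]-5-methoxyphenyl}undecanoate (key-step precursor) | COC(=O)CCc1cc(OC)cc(OC)c1Oc1cc(OC)cc(CCCCCCCCCCC(=O)OC)c1 | intermediate
10 | macrocyclic (Z)-C3=C4 enediol bis(trimethylsilyl) ether, OMe at position 1 of ring A and positions 2 and 4 of ring B (key-step product) | COc1cc2cc(c1)Oc1c(OC)cc(OC)cc1CC/C(O[Si](C)(C)C)=C(/O[Si](C)(C)C)CCCCCCCCCC2 | intermediate
11 | macrocyclic C3,C4-dione, OMe at position 1 of ring A and positions 2 and 4 of ring B | COc1cc2cc(c1)Oc1c(OC)cc(OC)cc1CCC(=O)C(=O)CCCCCCCCCC2 | intermediate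
12 | macrocyclic C3,C4-bis-hydrazone (C=N geometry not defined, not isolated) | COc1cc2cc(c1)Oc1c(OC)cc(OC)cc1CCC(=NN)C(=NN)CCCCCCCCCC2 | intermediate
13 | tri-O-methyl ether of the target, saturated C1–C14 chain | COc1cc2cc(c1)Oc1c(OC)cc(OC)cc1CCCCCCCCCCCCCC2 | intermediate
14 | CNP0173380.0, 2-oxa-1(1,3),3(1,2)-dibenzenacycloheptadecaphane-1^5,3^4,3^6-triol | Oc1cc2cc(c1)Oc1c(O)cc(O)cc1CCCCCCCCCCCCCC2 | target

**Count and risks**
Total steps: 9. Longest linear sequence: 8 steps (1 → 2 → 7 → 8 → 9 → 10 → 11 → 13 → 14, or equally from 3 and 4 through step 2).

Step 6 (acyloin ring closure). What may go wrong: intermolecular coupling to oligomers, or electron transfer to the aromatic ethers with cleavage of the diaryl ether, could outrun the ring closure. Fallback, setting out from 9 and returning at 13: both esters of 9 would be reduced with iBu2AlH in toluene at −78 °C to 11-{3-[2,4-dimethoxy-6-(3-oxopropyl)phenoxy]-5-methoxyphenyl}undecanal F1. Intramolecular McMurry coupling (TiCl3, Zn(Cu), DME, reflux, syringe-pump addition) would form the same C3–C4 bond as the macrocyclic C3=C4 alkene F2 (E/Z mixture expected, drawn E). Hydrogenation (H2, Pd/C, EtOAc) would then give 13 directly, bypassing 10 to 12.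

Step 7 (bromine oxidation). What may go wrong: electrophilic bromination of the electron-rich rings A and B could compete with attack on the enediol ether. Fallback, setting out from 10 and returning at 11: 10 would be hydrolysed (1 M HCl, THF, rt) to the racemic acyloin, expected as two regioisomers, the C4-hydroxy C3-ketone F3 and the C3-hydroxy C4-ketone F4. The mixture would be oxidised with Cu(OAc)2 in aqueous AcOH at 80 °C, and both isomers should converge on the single dione 11 without any electrophilic halogen.

Step 8 (double Wolff–Kishner). What may go wrong: reduction of the vicinal hydrazones could stall or diverge (azine formation, olefin or mono-ketone by-products), and hot alkali could partly cleave methyl ethers. Fallback, setting out from 11 and returning at 13: the bis-hydrazone 12 would be made and isolated (N2H4·H2O, EtOH, reflux). Oxidation with yellow HgO (cat. KOH, toluene, reflux) would expel two N2 and give the 20-membered C3≡C4 cycloalkyne F5, unstrained at this ring size. Hydrogenation (H2, Pd/C, EtOAc) would then give 13.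

**Further compounds**
F1 | step 6 | 11-{3-[2,4-dimethoxy-6-(3-oxopropyl)phenoxy]-5-methoxyphenyl}undecanal | O=CCCc1cc(OC)cc(OC)c1Oc1cc(OC)cc(CCCCCCCCCCC=O)c1
F2 | step 6 | macrocyclic (E)-C3=C4 alkene, OMe at position 1 of ring A and positions 2 and 4 of ring B | COc1cc2cc(c1)Oc1c(OC)cc(OC)cc1CC/C=C/CCCCCCCCCC2
F3 | step 7 | macrocyclic acyloin, C4-hydroxy C3-ketone (racemic), OMe at position 1 of ring A and positions 2 and 4 of ring B | COc1cc2cc(c1)Oc1c(OC)cc(OC)cc1CCC(=O)C(O)CCCCCCCCCC2
F4 | step 7 | macrocyclic acyloin, C3-hydroxy C4-ketone (racemic), OMe at position 1 of ring A and positions 2 and 4 of ring B | COc1cc2cc(c1)Oc1c(OC)cc(OC)cc1CCC(O)C(=O)CCCCCCCCCC2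
F5 | step 8 | macrocyclic C3≡C4 cycloalkyne, OMe at position 1 of ring A and positions 2 and 4 of ring B | COc1cc2cc(c1)Oc1c(OC)cc(OC)cc1CCC#CCCCCCCCCCC2
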